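**Plan**

Notation: benzofuran numbering; ring A is the benzo ring, ring B the syringyl ring on C2, ring C the resorcinol ring, and C9 the CH2OH carbon. The retrosynthesis cuts, in order, four O–Si bonds, the C5 styryl C=C (phosphonate olefination), the aryl ether bond O1–C7a (palladium C–O coupling), C2–C3 (aldol), and C3a–C3 (Claisen allyl transfer on vanillin).
Enabling feature: O1–C7a ties the C2 oxygen to an sp2 carbon of ring A and touches neither stereocentre. C7a is also the carbon that carries the phenol oxygen of vanillin, so that oxygen can leave as triflate while a finished acyclic C2/C3 diad is brought in unchanged.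
Forward order: vanillin gives the ring A arylacetic acid (OTf at C7a, dioxolane at C5), which is loaded onto the auxiliary. The aldol with silylated syringaldehyde joins rings A and B. After reduction and C9 silylation the dihydrofuran, the only ring made, is closed. Ring C is attached last by olefination, and fluoride then removes the silyl groups.
Stereochemistry: one Evans syn-aldol under (R)-4-benzyl-2-oxazolidinone control sets both centres. Syn in the chain corresponds to 2,3-trans in the ring, and no later step breaks a bond at C2 or C3. The E-alkene comes from the phosphonate olefination.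

Key step: step 12

Assumption: the ortho-substituted ring A arylacetyl imide is taken to follow the normal Evans sense of induction known for propionyl and phenylacetyl imides, so the (R)-auxiliary should deliver the (2R,3R) syn adduct.

Step 1
Reactants: 1 vanillin (4-hydroxy-3-methoxybenzaldehyde); 2 allyl bromide
Product: 3 4-(allyloxy)-3-methoxybenzaldehyde
Conditions: K2CO3, acetone, reflux
Reagents that add atoms: none
Why: Williamson ether synthesis, in which K2CO3 deprotonates the acidic para-formyl phenol and the phenoxide displaces the unhindered allylic bromide by SN2 while the aldehyde stays inert.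

Step 2
Reactants: 3 4-(allyloxy)-3-methoxybenzaldehyde
Product: 4 5-allylvanillin (3-allyl-4-hydroxy-5-methoxybenzaldehyde)
Conditions: N,N-diethylaniline, 200 °C
Reagents that add atoms: none
Why: Aromatic Claisen rearrangement, whose [3,3]-sigmatropic shift can deliver the allyl group only to the single free ortho position (the future C3a), after which enolisation restores the phenol.

Step 3
Reactants: 4 5-allylvanillin
Product: 5 2-allyl-4-formyl-6-methoxyphenyl trifluoromethanesulfonate
Conditions: Tf2O, pyridine, CH2Cl2, 0 °C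
Reagents that add atoms: trifluoromethanesulfonic anhydride, O=S(=O)(OS(=O)(=O)C(F)(F)F)C(F)(F)F
Why: Routine O-sulfonylation of a phenol, which turns the vanillin oxygen at the future C7a into the leaving group of the key step and, by removing the donor phenol, makes the aldehyde electrophilic enough for acetalisation.

Step 4
Reactants: 5 2-allyl-4-formyl-6-methoxyphenyl trifluoromethanesulfonate
Product: 6 2-allyl-4-(1,3-dioxolan-2-yl)-6-methoxyphenyl trifluoromethanesulfonate
Conditions: ethylene glycol, p-TsOH·H2O (cat.), toluene, reflux, Dean–Stark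
Reagents that add atoms: ethylene glycol, OCCO
Why: Acid-catalysed acetalisation with azeotropic removal of water masks the C5 aldehyde against the later enolate and hydride steps, and the aryl triflate and terminal alkene are inert to catalytic sulfonic acid.

Step 5
Reactants: 6 2-allyl-4-(1,3-dioxolan-2-yl)-6-methoxyphenyl trifluoromethanesulfonate
Product: 8 4-(1,3-dioxolan-2-yl)-2-methoxy-6-(2-oxoethyl)phenyl trifluoromethanesulfonate (arylacetaldehyde), via vicinal diol 7 (not isolated)
Conditions: OsO4 (cat.), NaIO4, 2,6-lutidine, dioxane/H2O, rt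
Reagents that add atoms: osmium tetroxide (oxygen carrier), O=[Os](=O)(=O)=O; sodium periodate (terminal oxygen source), [Na+].[O-]I(=O)(=O)=O
Why: Lemieux–Johnson oxidation, in which catalytic dihydroxylation of the only alkene and in situ periodate glycol cleavage excise the terminal carbon, while 2,6-lutidine keeps the medium near neutral so that the acetal and the enolisable aldehyde survive.

Step 6
Reactants: 8 arylacetaldehyde
Product: 9 2-[5-(1,3-dioxolan-2-yl)-3-methoxy-2-(trifluoromethylsulfonyloxy)phenyl]acetic acid
Conditions: NaClO2, NaH2PO4, 2-methyl-2-butene, t-BuOH/H2O, 0 °C to rt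
Reagents that add atoms: sodium chlorite, [Na+].[O-]Cl=O
Why: Pinnick oxidation takes the sensitive aldehyde to the acid without touching the benzylic CH2, and the phosphate buffer is tolerated by a dioxolane whose aryl ring is deactivated by the para triflate.

Step 7
Reactants: 9 ring A arylacetic acid; 10 (R)-4-benzyl-2-oxazolidinone
Product: 12 (4R)-4-benzyl-3-{2-[5-(1,3-dioxolan-2-yl)-3-methoxy-2-(trifluoromethylsulfonyloxy)phenyl]acetyl}-1,3-oxazolidin-2-one, via mixed pivalic anhydride 11 (not isolated)
Conditions: t-BuCOCl, Et3N, THF, −20 °C; then LiCl, 10, −20 °C to rt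
Reagents that add atoms: none
Why: N-Acylation of the Evans auxiliary through a mixed anhydride under Et3N/LiCl avoids strong base and ketene-prone acid chloride chemistry, with attack at the less hindered arylacetyl carbonyl and the auxiliary stereocentre left untouched.

Step 8
Reactants: 13 syringaldehyde (4-hydroxy-3,5-dimethoxybenzaldehyde)
Product: 14 3,5-dimethoxy-4-(triisopropylsilyloxy)benzaldehyde
Conditions: i-Pr3SiCl, imidazole, DMF, rt
Reagents that add atoms: chlorotriisopropylsilane, CC(C)[Si](Cl)(C(C)C)C(C)C
Why: Standard imidazole-promoted phenol silylation, the bulky TIPS group being chosen because it must outlast borohydride, hot carbonate and a phosphonate anion yet fall to fluoride at the end.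

Step 9
Reactants: 12 ring A arylacetyl imide; 14 3,5-dimethoxy-4-(triisopropylsilyloxy)benzaldehyde
Product: 17 (4R)-4-benzyl-3-{(2R,3R)-3-[3,5-dimethoxy-4-(triisopropylsilyloxy)phenyl]-2-[5-(1,3-dioxolan-2-yl)-3-methoxy-2-(trifluoromethylsulfonyloxy)phenyl]-3-hydroxypropanoyl}-1,3-oxazolidin-2-one (syn aldol adduct), via Z boron enolate 15 (not isolated), via boron aldolate 16 (not isolated)
Conditions: n-Bu2BOTf, i-Pr2NEt, CH2Cl2, −78 to 0 °C; 14, −78 to 0 °C; then pH 7 buffer, MeOH, H2O2, 0 °C
Reagents that add atoms: none
Why: Evans syn-aldol reaction, in which soft enolisation gives the Z boron enolate and a closed Zimmerman–Traxler chair with opposed imide dipoles brings the aldehyde to the enolate face remote from the benzyl group, so that the (R)-auxiliary sets both new centres (future C3 and C2) as 2R,3R in the syn relationship.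

Step 10
Reactants: 17 syn aldol adduct
Product: 18 (1R,2S)-1-[3,5-dimethoxy-4-(triisopropylsilyloxy)phenyl]-2-[5-(1,3-dioxolan-2-yl)-3-methoxy-2-(trifluoromethylsulfonyloxy)phenyl]propane-1,3-diol
Conditions: LiBH4, MeOH, THF, 0 °C
Reagents that add atoms: none
Why: Reductive cleavage of the N-acyl oxazolidinone at the exocyclic carbonyl gives the C9 primary alcohol and recovered auxiliary without breaking a bond at either stereocentre (the descriptor at the future C3 changes from R to S only through CIP ranking), and aryl triflate, acetal and silyl ether are inert to borohydride.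

Step 11
Reactants: 18 (1R,2S)-1,3-diol
Product: 19 2-{(1R,2S)-1-[3,5-dimethoxy-4-(triisopropylsilyloxy)phenyl]-1-hydroxy-3-(triisopropylsilyloxy)propan-2-yl}-4-(1,3-dioxolan-2-yl)-6-methoxyphenyl trifluoromethanesulfonate
Conditions: i-Pr3SiCl, imidazole, DMF, 0 °C to rt
Reagents that add atoms: chlorotriisopropylsilane, CC(C)[Si](Cl)(C(C)C)C(C)C
Why: Sterically controlled monosilylation distinguishes the primary C9 hydroxyl from the crowded secondary benzylic C2 hydroxyl, and TIPS is preferred to a smaller silyl group because it resists O-to-O migration onto a neighbouring alkoxide under the basic conditions that follow.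

Step 12
Reactants: 19 (1R,2S)-configured ring A triflate with free C2 carbinol
Product: 20 (2R,3S)-2-[3,5-dimethoxy-4-(triisopropylsilyloxy)phenyl]-5-(1,3-dioxolan-2-yl)-7-methoxy-3-[(triisopropylsilyloxy)methyl]-2,3-dihydrobenzofuran
Conditions: Pd(OAc)2 (cat.), t-BuXPhos (2-di-tert-butylphosphino-2',4',6'-triisopropylbiphenyl), Cs2CO3, dry toluene, 80 °C
Reagents that add atoms: none
Why: Zerovalent palladium, formed in situ from Pd(OAc)2 and carrying one bulky phosphine, adds oxidatively into the C7a–OTf bond of ring A, the cationic divalent arylpalladium centre binds the C2 hydroxyl, Cs2CO3 removes the proton of the bound alcohol, and C–O reductive elimination forges O1–C7a and returns zerovalent palladium. The closest known reaction type is the intramolecular Buchwald–Hartwig etherification of aryl halides bearing secondary alcohols with di-tert-butyl(biaryl)phosphines and Cs2CO3, which furnishes 2-substituted dihydrobenzofurans without loss of carbinol configuration, while aryl triflates are proven electrophiles in the sister C–O (diaryl ether) and C–N couplings run with the same weak bases. The single ring formed, the five-membered dihydrofuran, closes by ring-contracting reductive elimination from a six-membered oxapalladacycle (Pd, O1, C2, C3, C3a, C7a) and not by substitution at a carbon stereocentre. No stereocentre is created and no bond to C2 or C3 is broken, so the syn (1R,2S) diad of 19 is transcribed into the 2,3-trans (2R,3S) ring of 20. Three selectivities are needed: reductive elimination over beta-hydride elimination of the secondary alkoxide (secured by the bulky electron-rich ligand, which leaves no open cis site), C–O insertion over S–O cleavage of the triflate (secured by dry, sparingly soluble Cs2CO3 in toluene, which generates alkoxide only on palladium), and O1 over the C9 oxygen, which could close an isomeric five-membered ring (secured by the non-migrating TIPS ether).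

Step 13
Reactants: 20 dihydrobenzofuran acetal
Product: 21 (2R,3S)-2-[3,5-dimethoxy-4-(triisopropylsilyloxy)phenyl]-7-methoxy-3-[(triisopropylsilyloxy)methyl]-2,3-dihydrobenzofuran-5-carbaldehyde
Conditions: PPTS (cat.), acetone/H2O, 40 °C
Reagents that add atoms: water, O
Why: Mild acid-catalysed acetal hydrolysis, made easy because O1 now sits para to C5 and stabilises the oxocarbenium ion, so that a pyridinium acid suffices and both TIPS ethers and the C2 benzylic ether remain intact.

Step 14
Reactants: 22 3,5-dihydroxybenzaldehyde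
Product: 23 3,5-bis(tert-butyldimethylsilyloxy)benzaldehyde
Conditions: t-BuMe2SiCl, imidazole, DMF, rt
Reagents that add atoms: tert-butylchlorodimethylsilane, CC(C)(C)[Si](C)(C)Cl
Why: Standard imidazole-promoted silylation caps both unhindered phenols of ring C with a fluoride-labile group.

Step 15
Reactants: 23 3,5-bis(tert-butyldimethylsilyloxy)benzaldehyde
Product: 24 [3,5-bis(tert-butyldimethylsilyloxy)phenyl]methanol
Conditions: NaBH4, MeOH/THF, 0 °C
Reagents that add atoms: none
Why: Borohydride reduction of an aryl aldehyde is fast at low temperature and leaves the aryl silyl ethers in place.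

Step 16
Reactants: 24 [3,5-bis(tert-butyldimethylsilyloxy)phenyl]methanol
Product: 25 3,5-bis(tert-butyldimethylsilyloxy)benzyl bromide
Conditions: CBr4, PPh3, CH2Cl2, 0 °C
Reagents that add atoms: carbon tetrabromide, BrC(Br)(Br)Br
Why: The Appel reaction converts the primary benzylic alcohol into the bromide under essentially neutral conditions that do not endanger the silyl ethers.

Step 17
Reactants: 25 3,5-bis(tert-butyldimethylsilyloxy)benzyl bromide
Product: 26 diethyl [3,5-bis(tert-butyldimethylsilyloxy)benzyl]phosphonate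
Conditions: P(OEt)3, neat, 130 °C
Reagents that add atoms: triethyl phosphite, CCOP(OCC)OCC
Why: Michaelis–Arbuzov reaction, in which SN2 attack of phosphorus on the reactive benzylic bromide and dealkylation by bromide give the phosphonate with volatile bromoethane as the only co-product.

Step 18
Reactants: 21 C5 aldehyde; 26 ring C benzylphosphonate
Product: 28 (2R,3S)-5-[(E)-3,5-bis(tert-butyldimethylsilyloxy)styryl]-2-[3,5-dimethoxy-4-(triisopropylsilyloxy)phenyl]-7-methoxy-3-[(triisopropylsilyloxy)methyl]-2,3-dihydrobenzofuran, via potassium phosphonate carbanion 27 (not isolated)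
Conditions: KN(SiMe3)2 (slight deficit relative to 26), THF, 0 °C; then 21, 0 °C to rt
Reagents that add atoms: none
Why: Horner–Wadsworth–Emmons olefination, in which the semi-stabilised benzylphosphonate anion adds reversibly to the aryl aldehyde and the adduct leading to the E-stilbene collapses preferentially, while a non-nucleophilic amide base used in deficit spares the aryl silyl ethers and the C3–H.

Step 19
Reactants: 28 tetrasilylated stilbene
Product: 29 gnetucleistol F, (2R,3S)-5-[(E)-3,5-dihydroxystyryl]-2-(4-hydroxy-3,5-dimethoxyphenyl)-3-(hydroxymethyl)-7-methoxy-2,3-dihydrobenzofuran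
Conditions: n-Bu4NF, AcOH, THF, 0 °C to rt
Reagents that add atoms: none
Why: Fluoride-driven desilylation removes all four silyl groups in one operation, with AcOH buffering the phenoxides so that quinone-methide opening of the 2-(4-hydroxyaryl)dihydrofuran, and with it C2 epimerisation, is suppressed.

**Compound list**

1 | vanillin | COc1cc(C=O)ccc1O | starting material
2 | allyl bromide | C=CCBr | starting material
3 | 4-(allyloxy)-3-methoxybenzaldehyde | C=CCOc1ccc(C=O)cc1OC | intermediate
4 | 5-allylvanillin | C=CCc1cc(C=O)cc(OC)c1O | intermediate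
5 | 2-allyl-4-formyl-6-methoxyphenyl triflate | C=CCc1cc(C=O)cc(OC)c1OS(=O)(=O)C(F)(F)F | intermediate
6 | 2-allyl-4-(1,3-dioxolan-2-yl)-6-methoxyphenyl triflate | C=CCc1cc(C2OCCO2)cc(OC)c1OS(=O)(=O)C(F)(F)F | intermediate
7 | 2-(2,3-dihydroxypropyl)-4-(1,3-dioxolan-2-yl)-6-methoxyphenyl triflate (formed in situ, carbinol centre unassigned) | OCC(O)Cc1cc(C2OCCO2)cc(OC)c1OS(=O)(=O)C(F)(F)F | intermediate
8 | 4-(1,3-dioxolan-2-yl)-2-methoxy-6-(2-oxoethyl)phenyl triflate | O=CCc1cc(C2OCCO2)cc(OC)c1OS(=O)(=O)C(F)(F)F | intermediate
9 | 2-[5-(1,3-dioxolan-2-yl)-3-methoxy-2-(triflyloxy)phenyl]acetic acid | OC(=O)Cc1cc(C2OCCO2)cc(OC)c1OS(=O)(=O)C(F)(F)F | intermediate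
10 | (R)-4-benzyl-2-oxazolidinone | O=C1N[C@H](Cc2ccccc2)CO1 | starting material
11 | mixed anhydride of 9 with pivalic acid (formed in situ) | CC(C)(C)C(=O)OC(=O)Cc1cc(C2OCCO2)cc(OC)c1OS(=O)(=O)C(F)(F)F | intermediate
12 | (4R)-N-(ring A arylacetyl)-4-benzyloxazolidin-2-one | O=C(Cc1cc(C2OCCO2)cc(OC)c1OS(=O)(=O)C(F)(F)F)N1C(=O)OC[C@H]1Cc1ccccc1 | intermediate
13 | syringaldehyde | COc1cc(C=O)cc(OC)c1O | starting material
14 | 3,5-dimethoxy-4-(triisopropylsilyloxy)benzaldehyde | COc1cc(C=O)cc(OC)c1O[Si](C(C)C)(C(C)C)C(C)C | intermediate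
15 | Z dibutylboron enolate of 12 (formed in situ) | CCCCB(CCCC)O/C(=C\c1cc(C2OCCO2)cc(OC)c1OS(=O)(=O)C(F)(F)F)N1C(=O)OC[C@H]1Cc1ccccc1 | intermediate
16 | dibutylboron aldolate of 17 (formed in situ) | COc1cc([C@@H]([C@H](C(=O)N2C(=O)OC[C@H]2Cc2ccccc2)c2cc(C3OCCO3)cc(OC)c2OS(=O)(=O)C(F)(F)F)OB(CCCC)CCCC)cc(OC)c1O[Si](C(C)C)(C(C)C)C(C)C | intermediate
17 | (4R,2'R,3'R) syn aldol adduct | COc1cc([C@@H]([C@H](C(=O)N2C(=O)OC[C@H]2Cc2ccccc2)c2cc(C3OCCO3)cc(OC)c2OS(=O)(=O)C(F)(F)F)O)cc(OC)c1O[Si](C(C)C)(C(C)C)C(C)C | intermediate
18 | (1R,2S)-1,3-diol | COc1cc([C@@H]([C@H](CO)c2cc(C3OCCO3)cc(OC)c2OS(=O)(=O)C(F)(F)F)O)cc(OC)c1O[Si](C(C)C)(C(C)C)C(C)C | intermediate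
19 | (1R,2S) key-step precursor: ring A triflate, free C2 carbinol, C9 TIPS ether, C5 dioxolane | COc1cc([C@@H]([C@H](CO[Si](C(C)C)(C(C)C)C(C)C)c2cc(C3OCCO3)cc(OC)c2OS(=O)(=O)C(F)(F)F)O)cc(OC)c1O[Si](C(C)C)(C(C)C)C(C)C | intermediate
20 | (2R,3S) key-step product: 2,3-trans-dihydrobenzofuran with C5 dioxolane | COc1cc([C@@H]2Oc3c(OC)cc(C4OCCO4)cc3[C@H]2CO[Si](C(C)C)(C(C)C)C(C)C)cc(OC)c1O[Si](C(C)C)(C(C)C)C(C)C | intermediate
21 | (2R,3S)-dihydrobenzofuran-5-carbaldehyde | COc1cc([C@@H]2Oc3c(OC)cc(C=O)cc3[C@H]2CO[Si](C(C)C)(C(C)C)C(C)C)cc(OC)c1O[Si](C(C)C)(C(C)C)C(C)C | intermediate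
22 | 3,5-dihydroxybenzaldehyde | O=Cc1cc(O)cc(O)c1 | starting material
23 | 3,5-bis(tert-butyldimethylsilyloxy)benzaldehyde | O=Cc1cc(O[Si](C)(C)C(C)(C)C)cc(O[Si](C)(C)C(C)(C)C)c1 | intermediate
24 | [3,5-bis(tert-butyldimethylsilyloxy)phenyl]methanol | OCc1cc(O[Si](C)(C)C(C)(C)C)cc(O[Si](C)(C)C(C)(C)C)c1 | intermediate
25 | 3,5-bis(tert-butyldimethylsilyloxy)benzyl bromide | BrCc1cc(O[Si](C)(C)C(C)(C)C)cc(O[Si](C)(C)C(C)(C)C)c1 | intermediate
26 | diethyl [3,5-bis(tert-butyldimethylsilyloxy)benzyl]phosphonate | CCOP(=O)(OCC)Cc1cc(O[Si](C)(C)C(C)(C)C)cc(O[Si](C)(C)C(C)(C)C)c1 | intermediate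
27 | potassium carbanion of 26 (formed in situ) | [K+].CCOP(=O)(OCC)[CH-]c1cc(O[Si](C)(C)C(C)(C)C)cc(O[Si](C)(C)C(C)(C)C)c1 | intermediate
28 | (2R,3S,E) tetrasilylated gnetucleistol F | COc1cc([C@@H]2Oc3c(OC)cc(/C=C/c4cc(O[Si](C)(C)C(C)(C)C)cc(O[Si](C)(C)C(C)(C)C)c4)cc3[C@H]2CO[Si](C(C)C)(C(C)C)C(C)C)cc(OC)c1O[Si](C(C)C)(C(C)C)C(C)C | intermediate
29 | gnetucleistol F | COc1cc([C@@H]2Oc3c(OC)cc(/C=C/c4cc(O)cc(O)c4)cc3[C@H]2CO)cc(OC)c1O | target

**Step count and risks**

Total steps: 19. Longest linear sequence: 14 (steps 1–7, 9–13, 18, 19).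

1. Step 12.
   - What may go wrong: sluggish oxidative addition at the doubly ortho-substituted C7a, sulfur–oxygen cleavage of the sulfonate by base, or beta-hydride elimination of the palladium alkoxide.
   - Fallback, from 19 back to the route at 21: the ring is closed from the other side, at C2–O1.
   - The triflyl group of 19 is removed on purpose with aqueous Et4NOH in dioxane at room temperature to give the ring A phenol F1.
   - Catalytic p-TsOH in moist acetone then ionises the electron-rich C2 benzylic alcohol, and the phenol captures the cation anti to the C3 substituent to give the 2,3-trans ring.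
   - The acetal, now activated, is hydrolysed in the same pot, so 21 is reached directly.
   - C2 is then re-set under control of C3, which still carries the absolute configuration from the aldol.

2. Step 9.
   - What may go wrong: incomplete addition to the electron-rich aldehyde and retro-aldol cleavage of the aldolate, with erosion of diastereoselectivity.
   - Fallback, from 13 and 12 (through enolate 15) back to the route at 19: the donor on ring B is switched off during C–C bond formation.
   - Syringaldehyde 13 is acetylated (Ac2O, pyridine) to 4-acetoxy-3,5-dimethoxybenzaldehyde F2.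
   - Enolate 15 adds to F2 to give the boron aldolate F3 and, after the same buffered peroxide work-up, the acetate aldol adduct F4.
   - LiBH4 removes the auxiliary and the aryl acetate together to give the phenolic triol F5.
   - Two equivalents of i-Pr3SiCl with imidazole silylate the phenol and the primary alcohol in one operation to give 19.

3. Step 10.
   - What may go wrong: retro-aldol fragmentation of the metal alkoxide before hydride delivery, favoured by the stabilised arylacetyl enolate as leaving group.
   - Fallback, from 17 back to the route at 19: the carbinol is masked so that no alkoxide can form.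
   - Et3SiCl, imidazole and DMAP in DMF give the C2 triethylsilyl ether F6, and LiBH4 then gives the primary alcohol F7.
   - i-Pr3SiCl and imidazole give the fully silylated triflate F8.
   - AcOH/THF/H2O at room temperature removes only the triethylsilyl group; the acetal is still protected by the deactivating para triflate, and 19 results.

**Further compounds**

F1 | step 12 | (1R,2S)-2-[5-(1,3-dioxolan-2-yl)-2-hydroxy-3-methoxyphenyl]-1-[3,5-dimethoxy-4-(triisopropylsilyloxy)phenyl]-3-(triisopropylsilyloxy)propan-1-ol | COc1cc([C@@H]([C@H](CO[Si](C(C)C)(C(C)C)C(C)C)c2cc(C3OCCO3)cc(OC)c2O)O)cc(OC)c1O[Si](C(C)C)(C(C)C)C(C)C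
F2 | step 9 | 4-acetoxy-3,5-dimethoxybenzaldehyde | COc1cc(C=O)cc(OC)c1OC(C)=O
F3 | step 9 | dibutylboron aldolate of F4 (formed in situ) | COc1cc([C@@H]([C@H](C(=O)N2C(=O)OC[C@H]2Cc2ccccc2)c2cc(C3OCCO3)cc(OC)c2OS(=O)(=O)C(F)(F)F)OB(CCCC)CCCC)cc(OC)c1OC(C)=O
F4 | step 9 | (4R,2'R,3'R) syn aldol adduct with ring B acetate | COc1cc([C@@H]([C@H](C(=O)N2C(=O)OC[C@H]2Cc2ccccc2)c2cc(C3OCCO3)cc(OC)c2OS(=O)(=O)C(F)(F)F)O)cc(OC)c1OC(C)=O
F5 | step 9 | (1R,2S)-1-(4-hydroxy-3,5-dimethoxyphenyl)-2-[5-(1,3-dioxolan-2-yl)-3-methoxy-2-(triflyloxy)phenyl]propane-1,3-diol | COc1cc([C@@H]([C@H](CO)c2cc(C3OCCO3)cc(OC)c2OS(=O)(=O)C(F)(F)F)O)cc(OC)c1O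
F6 | step 10 | C2 triethylsilyl ether of aldol adduct 17 | COc1cc([C@@H]([C@H](C(=O)N2C(=O)OC[C@H]2Cc2ccccc2)c2cc(C3OCCO3)cc(OC)c2OS(=O)(=O)C(F)(F)F)O[Si](CC)(CC)CC)cc(OC)c1O[Si](C(C)C)(C(C)C)C(C)C
F7 | step 10 | (2S,3R)-primary alcohol with C2 triethylsilyl ether | COc1cc([C@@H]([C@H](CO)c2cc(C3OCCO3)cc(OC)c2OS(=O)(=O)C(F)(F)F)O[Si](CC)(CC)CC)cc(OC)c1O[Si](C(C)C)(C(C)C)C(C)C
F8 | step 10 | C2 triethylsilyl ether of 19 | COc1cc([C@@H]([C@H](CO[Si](C(C)C)(C(C)C)C(C)C)c2cc(C3OCCO3)cc(OC)c2OS(=O)(=O)C(F)(F)F)O[Si](CC)(CC)CC)cc(OC)c1O[Si](C(C)C)(C(C)C)C(C)C
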